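**Retrosynthetic overview**
- Feature: coumarin numbering is used, also for the open-chain precursors (unprimed: 4,7-dimethoxy half, benzene ring A; primed: 7'-hydroxy half, benzene ring B). Rings A and B are both resorcinol-type arenes (oxygen on C7/C8a and on C7'/C8a') in which the acyl-bearing carbon C4a (C4a') sits next to the methyl-bearing carbon C5 (C5'). The biaryl bond C8-C6' connects the alpha carbon of one acetoacetate chain with the gamma carbon of a second one.
- Last rings: both pyranone rings are cut back (7'-O-benzyl removal, 4- and 4'-O-methylation, double diethyl carbonate annulation) to a biaryl bis(ortho-hydroxyacetophenone) carrying 7-OMe and 7'-OBn.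
- Key disconnection: rings A and B are opened in one operation at C5-C6, C4a-C8a, C5'-C6' and C4a'-C8a'. This leaves two molecules of pent-3-yn-2-one and one linked bis(1-methoxy-1-silyloxy-3-alkoxydiene). In the forward direction ring A should close first, ring B second, and the two pyranones last.
- Precursor: the bis-diene comes from a diester by twofold dienolate silylation. The diester comes from SN2 alkylation of methyl acetoacetate (C8) with a 4-chloro-3-benzyloxycrotonate (C6'), followed by enolate O-methylation. The axis therefore starts as an sp3-sp3 bond, and the 7-OMe/7'-OBn difference is fixed in the two enol ethers.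

Key step: step 5

Assumption: the target SMILES gives no descriptor for the hindered C8-C6' axis, so the racemic atropisomer mixture is taken as the goal and no step controls the axis.
Remark: compound 1 is a catalogue chemical (the trimethyl orthoformate enol ether of methyl 4-chloroacetoacetate).

**Step 1**
Reactants: 1 methyl (E)-4-chloro-3-methoxybut-2-enoate; 2 benzyl alcohol
Product: 3 methyl (E)-3-(benzyloxy)-4-chlorobut-2-enoate
Conditions: 2 (1.5 equiv), MsOH (5 mol %), toluene, 85 °C, 200 mbar, MeOH distilled off
Reagents that add atoms: none
Why: Acid-catalysed transetherification of a beta-alkoxyacrylate (C-protonation, mixed ketal, loss of methanol) is driven by removal of methanol, returns the thermodynamic E enol ether, and leaves the donor-deactivated conjugated ester and the primary chloride untouched at this temperature.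

**Step 2**
Reactants: 3 methyl (E)-3-(benzyloxy)-4-chlorobut-2-enoate; 4 methyl acetoacetate
Product: 5 dimethyl (2E)-5-acetyl-3-(benzyloxy)hex-2-enedioate (racemic)
Conditions: 4 (1.5 equiv), NaH (1.4 equiv), THF, 0 °C; then 3, NaI (10 mol %), DMF, 0 to 45 °C
Reagents that add atoms: none
Why: Acetoacetic ester alkylation, in which the soft sodium enolate displaces the iodide-activated allylic-type primary chloride by SN2 and makes the C8-C6' bond, the excess of 4 holds back double alkylation, and the new C8 stereocentre is racemic and disappears in step 3.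

**Step 3**
Reactants: 5 dimethyl (2E)-5-acetyl-3-(benzyloxy)hex-2-enedioate
Product: 6 dimethyl (2E)-3-(benzyloxy)-5-(1-methoxyethylidene)hex-2-enedioate (C7=C8 geometry not defined)
Conditions: KN(SiMe3)2 (1.05 equiv), 18-crown-6, THF, -78 °C; MeOTf (1.2 equiv), -78 to -20 °C
Reagents that add atoms: methyl trifluoromethanesulfonate, COS(=O)(=O)C(F)(F)F
Why: O-alkylation of an ambident beta-keto ester enolate, in which the dissociated potassium enolate meets the hard electrophile at oxygen while C-methylation would have to build a quaternary C8, the aprotic basic medium avoids the acid-catalysed exchange that would scramble the methyl and benzyl enol ethers, and either C7=C8 geometry serves because this bond becomes single in 7.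

**Step 4**
Reactants: 6 dimethyl (2E)-3-(benzyloxy)-5-(1-methoxyethylidene)hex-2-enedioate
Product: 7 linked bis-diene (1Z,3Z,5Z)-4-(benzyloxy)-1,6-dimethoxy-2-(1-methoxyethenyl)-1,6-bis(trimethylsilyloxy)hexa-1,3,5-triene
Conditions: Me3SiCl (4 equiv), then LiN(iPr)2 (2.5 equiv) added slowly, THF, -78 to 0 °C; pentane, filtration under Ar, used crude
Reagents that add atoms: chlorotrimethylsilane, C[Si](C)(C)Cl
Why: Kinetic gamma-deprotonation of a beta-alkoxy enoate followed by O-silylation, the standard way to 1-methoxy-1-silyloxy-3-alkoxydienes, is carried out twice with the silyl chloride present from the start, so that each ester dienolate (first at the doubly allylic C6'H2, then at C6H3) is trapped as it forms and no dianion is needed, and C8 should lie trans to C8' across C6'=C7' to avoid allylic strain (the ketene acetal geometries as drawn are of no consequence).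

**Step 5**
Reactants: 7 linked bis-diene; 8 pent-3-yn-2-one (two equivalents incorporated)
Product: 11 biaryl bis(ortho-hydroxyacetophenone) 1,1'-[6'-(benzyloxy)-2,4'-dihydroxy-6-methoxy-2',4-dimethylbiphenyl-3,3'-diyl]diethanone, via ring A silyl ether diene 9 (not isolated), via biaryl bis(silyl ether) 10 (not isolated)
Conditions: 8 (6 equiv), powdered 4 Å molecular sieves, BHT (cat.), toluene, sealed tube, 70 then 135 °C; 1 M HCl, THF, rt
Reagents that add atoms: none
Why: Proposed new method: each half of 7 is a dienyl ketene acetal (a 1,1,3-trioxygenated diene) with its largest HOMO coefficient at the terminus C6 or C6', so this carbon attacks the methyl-bearing beta carbon of 8 (the future C5 or C5') while the acetal carbon C8a or C8a' bonds to the acyl-bearing alpha carbon (C4a or C4a') in a strongly asynchronous thermal (4+2) cycloaddition, and each 1,4-cyclohexadiene ketal formed in this way loses methanol by 1,4-elimination to leave an aryl silyl ether. The closest known reaction type is the Diels-Alder aromatization of one such silyloxydiene with an alkynyl ketone or ester to a resorcinol derivative, and what goes beyond it is that two dienes, cross-conjugated through C8-C6', are consumed in one flask and that one of them reacts at a terminus bearing a bulky sp2 substituent. Ring A closes by intermolecular (4+2) addition across C6 and C8a (bonds C5-C6 and C4a-C8a) and is expected first, since C6 is an unsubstituted CH2 and the C8 substituent favours the s-cis form, which gives 9; ring B closes in the same mode across C6' and C8a' (bonds C5'-C6' and C4a'-C8a') at the higher temperature and gives 10. The step needs regioselectivity, secured by the complementary polarization of the donor-substituted dienes and the acceptor-substituted alkyne, and site selectivity among the three diene pairings, secured because neither end of the crossed pairing C8a=C8-C6'=C7' carries a hydrogen and because step 4 places C8 on the outer side of C6'=C7'. The sieves bind the released methanol before it can protonate the ketene acetal that survives in 9, and dilute acid at the end frees the two chelated phenols of 11. No stereocentre is left, because every sp3 centre of the primary adducts is lost on aromatization, and the hindered C8-C6' axis forms as a racemate.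

**Step 6**
Reactants: 11 biaryl bis(ortho-hydroxyacetophenone)
Product: 12 7'-(benzyloxy)-4,4'-dihydroxy-7-methoxy-5,5'-dimethyl-8,6'-bicoumarin
Conditions: NaH (10 equiv), (EtO)2CO, toluene, 110 °C; then 1 M HCl
Reagents that add atoms: diethyl carbonate, CCOC(=O)OCC
Why: Twofold Claisen-type C-ethoxycarbonylation of the methyl ketone enolates followed by lactonization onto the neighbouring phenoxides, the classical synthesis of 4-hydroxycoumarins from ortho-hydroxyacetophenones, closes both pyranone rings, and the benzyl and methyl ethers are inert to the base.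

**Step 7**
Reactants: 12 7'-(benzyloxy)-4,4'-dihydroxy-7-methoxy-5,5'-dimethyl-8,6'-bicoumarin
Product: 13 7'-(benzyloxy)-4,4',7-trimethoxy-5,5'-dimethyl-8,6'-bicoumarin
Conditions: Me2SO4 (3 equiv), K2CO3, acetone, reflux
Reagents that add atoms: dimethyl sulfate, COS(=O)(=O)OC
Why: O-methylation of the two acidic 4-hydroxycoumarin units (vinylogous acids) with a hard electrophile and a mild base should give the 4-methoxycoumarins rather than C3-methyl or 2-methoxychromone isomers, and no other free hydroxyl competes because O7' is still benzylated.

**Step 8**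
Reactants: 13 7'-(benzyloxy)-4,4',7-trimethoxy-5,5'-dimethyl-8,6'-bicoumarin
Product: 14 7'-hydroxy-4,4',7-trimethoxy-5,5'-dimethyl-8,6'-bicoumarin (target CNP0113839.0)
Conditions: H2 (1 atm), 10 % Pd/C, THF-MeOH, rt
Reagents that add atoms: none
Why: Catalytic hydrogenolysis of the aryl benzyl ether frees the 7'-hydroxyl, while the trisubstituted, donor-substituted C3=C4 bonds of the 4-methoxycoumarins should not be reduced under these mild conditions.

**Compound list**
1 | methyl (E)-4-chloro-3-methoxybut-2-enoate | COC(=O)/C=C(/OC)CCl | starting material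
2 | benzyl alcohol | OCc1ccccc1 | starting material
3 | methyl (E)-3-(benzyloxy)-4-chlorobut-2-enoate | COC(=O)/C=C(/OCc1ccccc1)CCl | intermediate
4 | methyl acetoacetate | CC(=O)CC(=O)OC | starting material
5 | dimethyl (2E)-5-acetyl-3-(benzyloxy)hex-2-enedioate, racemic | COC(=O)/C=C(/OCc1ccccc1)CC(C(C)=O)C(=O)OC | intermediate
6 | dimethyl (2E)-3-(benzyloxy)-5-(1-methoxyethylidene)hex-2-enedioate, C7=C8 geometry not defined | COC(=O)/C=C(/OCc1ccccc1)CC(C(=O)OC)=C(C)OC | intermediate
7 | linked bis-diene, (1Z,3Z,5Z)-4-(benzyloxy)-1,6-dimethoxy-2-(1-methoxyethenyl)-1,6-bis(trimethylsilyloxy)hexa-1,3,5-triene | C=C(OC)/C(/C=C(OCc1ccccc1)/C=C(/OC)O[Si](C)(C)C)=C(/OC)O[Si](C)(C)C | intermediate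
8 | pent-3-yn-2-one | CC#CC(C)=O | starting material
9 | 1-{3-[(1Z,3Z)-2-(benzyloxy)-4-methoxy-4-(trimethylsilyloxy)buta-1,3-dienyl]-4-methoxy-6-methyl-2-(trimethylsilyloxy)phenyl}ethanone (ring A closed, ring B diene intact) | CC(=O)c1c(C)cc(OC)c(/C=C(OCc2ccccc2)/C=C(/OC)O[Si](C)(C)C)c1O[Si](C)(C)C | intermediate
10 | bis(trimethylsilyl ether) of 11, racemic axis | CC(=O)c1c(C)cc(OC)c(c1O[Si](C)(C)C)-c1c(OCc2ccccc2)cc(O[Si](C)(C)C)c(C(C)=O)c1C | intermediate
11 | 1,1'-[6'-(benzyloxy)-2,4'-dihydroxy-6-methoxy-2',4-dimethylbiphenyl-3,3'-diyl]diethanone, racemic axis | CC(=O)c1c(C)cc(OC)c(c1O)-c1c(OCc2ccccc2)cc(O)c(C(C)=O)c1C | intermediate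
12 | 7'-(benzyloxy)-4,4'-dihydroxy-7-methoxy-5,5'-dimethyl-8,6'-bicoumarin, racemic axis | COc1cc(C)c2c(O)cc(=O)oc2c1-c1c(OCc3ccccc3)cc2oc(=O)cc(O)c2c1C | intermediate
13 | 7'-(benzyloxy)-4,4',7-trimethoxy-5,5'-dimethyl-8,6'-bicoumarin, racemic axis | COc1cc(C)c2c(OC)cc(=O)oc2c1-c1c(OCc3ccccc3)cc2oc(=O)cc(OC)c2c1C | intermediate
14 | 7'-hydroxy-4,4',7-trimethoxy-5,5'-dimethyl-8,6'-bicoumarin, racemic axis | COc1cc(C)c2c(OC)cc(=O)oc2c1-c1c(O)cc2oc(=O)cc(OC)c2c1C | target

Total step count: 8. Longest linear sequence: 8 steps (1 to 14).

**Steps most likely to fail**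

1) Step 5 (labelled step).
- What may go wrong: the cycloaddition at the substituted terminus C6' may lag so far behind the first one that the surviving ketene acetal is protonated. The ynone may polymerize at the temperature needed. The cross-conjugated polyene may be consumed unselectively.
- Fallback (sets out from 6, returns at 11): the three-component reaction is replaced by two separate two-component Diels-Alder aromatizations of the known single-diene kind, with ring B made first.
- One equivalent of LiN(iPr)2 with Me3SiCl in THF at -78 °C should remove only the more acidic, doubly allylic C6'-H of 6. This gives the mono(silyl ketene acetal) methyl 4-(benzyloxy)-6-methoxy-2-(1-methoxyethylidene)-6-(trimethylsilyloxy)hexa-3,5-dienoate F1.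
- F1 holds one electron-rich diene only. It can be heated with 8 in toluene or pressurized with it (12 kbar, CH2Cl2, rt) without a second sensitive group being at stake.
- Dilute acid then gives methyl 2-[3-acetyl-6-(benzyloxy)-4-hydroxy-2-methylphenyl]-3-methoxybut-2-enoate F2, in which ring B and the axis bond are in place.
- Persilylation of F2 with LiN(iPr)2 (3.5 equiv) and Me3SiCl gives 2-{6-(benzyloxy)-2-methyl-4-(trimethylsilyloxy)-3-[1-(trimethylsilyloxy)ethenyl]phenyl}-1,3-dimethoxy-1-(trimethylsilyloxy)buta-1,3-diene F3.
- The cycloaddition of F3 with 8 takes place at the unsubstituted C6H2 terminus. Acid work-up removes all silyl groups and returns to 11.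

2) Step 4.
- What may go wrong: the second deprotonation may stay incomplete. C-silylation may compete. The bis(ketene acetal) may hydrolyse on isolation. C8 may end up on the inner side of C6'=C7'.
- Fallback (sets out from 6, returns at 11): the lithium amide enolization is replaced by soft enolization with tBuMe2SiOTf (2.5 equiv) and Et3N in Et2O at 0 °C. Each ester carbonyl is silylated first and the amine then removes the gamma proton, so no strong base and no polyanion are involved.
- This should give 4-(benzyloxy)-1,6-bis(tert-butyldimethylsilyloxy)-1,6-dimethoxy-2-(1-methoxyethenyl)hexa-1,3,5-triene F4, which is robust enough for filtration through deactivated silica.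
- F4 takes the place of 7 in the cycloaddition with 8. Bu4NF/AcOH in THF, used in place of dilute acid, returns to the route at 11.

3) Step 3.
- What may go wrong: C-methylation at C8 may compete, and the enolate oxygen may close onto C7' with loss of benzyl alcohol and aromatization to a furan.
- Fallback (sets out from 5, returns at 11): O7 is carried as a silyl ether through the key step and methylated afterwards.
- Me3SiCl and Et3N in CH2Cl2 turn 5 into dimethyl (2E)-3-(benzyloxy)-5-[1-(trimethylsilyloxy)ethylidene]hex-2-enedioate F5.
- Twofold deprotonation and silylation as in step 4 gives 4-(benzyloxy)-1,6-dimethoxy-1,6-bis(trimethylsilyloxy)-2-[1-(trimethylsilyloxy)ethenyl]hexa-1,3,5-triene F6.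
- Double cycloaddition of F6 with 8 and acid work-up as in step 5 gives 1,1'-[6'-(benzyloxy)-2,4',6-trihydroxy-2',4-dimethylbiphenyl-3,3'-diyl]diethanone F7.
- In F7 only the 7-hydroxyl is not chelated to an acetyl group. One equivalent of MeI with K2CO3 in acetone should therefore methylate it selectively, a known selectivity of 2,4-dihydroxyacetophenones, and return to 11.

**Further compounds**
F1 | step 5 | methyl 4-(benzyloxy)-6-methoxy-2-(1-methoxyethylidene)-6-(trimethylsilyloxy)hexa-3,5-dienoate | CC(OC)=C(C(=O)OC)/C=C(OCc1ccccc1)/C=C(/OC)O[Si](C)(C)C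
F2 | step 5 | methyl 2-[3-acetyl-6-(benzyloxy)-4-hydroxy-2-methylphenyl]-3-methoxybut-2-enoate | CC(OC)=C(C(=O)OC)c1c(OCc2ccccc2)cc(O)c(C(C)=O)c1C
F3 | step 5 | 2-{6-(benzyloxy)-2-methyl-4-(trimethylsilyloxy)-3-[1-(trimethylsilyloxy)ethenyl]phenyl}-1,3-dimethoxy-1-(trimethylsilyloxy)buta-1,3-diene | C=C(OC)C(=C(OC)O[Si](C)(C)C)c1c(OCc2ccccc2)cc(O[Si](C)(C)C)c(C(=C)O[Si](C)(C)C)c1C
F4 | step 4 | 4-(benzyloxy)-1,6-bis(tert-butyldimethylsilyloxy)-1,6-dimethoxy-2-(1-methoxyethenyl)hexa-1,3,5-triene | C=C(OC)/C(/C=C(OCc1ccccc1)/C=C(/OC)O[Si](C)(C)C(C)(C)C)=C(/OC)O[Si](C)(C)C(C)(C)C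
F5 | step 3 | dimethyl (2E)-3-(benzyloxy)-5-[1-(trimethylsilyloxy)ethylidene]hex-2-enedioate | COC(=O)/C=C(/OCc1ccccc1)CC(C(=O)OC)=C(C)O[Si](C)(C)C
F6 | step 3 | 4-(benzyloxy)-1,6-dimethoxy-1,6-bis(trimethylsilyloxy)-2-[1-(trimethylsilyloxy)ethenyl]hexa-1,3,5-triene | C=C(O[Si](C)(C)C)/C(/C=C(OCc1ccccc1)/C=C(/OC)O[Si](C)(C)C)=C(/OC)O[Si](C)(C)C
F7 | step 3 | 1,1'-[6'-(benzyloxy)-2,4',6-trihydroxy-2',4-dimethylbiphenyl-3,3'-diyl]diethanone | CC(=O)c1c(C)cc(O)c(c1O)-c1c(OCc2ccccc2)cc(O)c(C(C)=O)c1C
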